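The route rests on ring A: its ester carbon C1 lies between C2, which bears the prenyloxy oxygen, and C6, which bears the diaryl ether oxygen to ring B (methyl at C4). That 1,2,3-array is what a 3-alkoxybenzyne delivers when a nucleophile adds at the aryne carbon remote from the alkoxy group and an electrophile is taken up next to it. One operation therefore forges the C6–O and C1–CO2 bonds from three pieces: a MOM-protected 2-silylaryl triflate made from orcinol, the potassium phenoxide of a ring B salicyl alcohol (MOM and TIPS protected) and CO2. Esterification, one acidic global deprotection and double O-prenylation complete the target.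

Key step: step 10

Remark: the target has no stereocentre and no stereogenic double bond, so nothing stereochemical has to be controlled; salts that are only protonated on work-up are shown as the neutral compounds.

Step 1
Reactants: 1 orcinol (5-methylbenzene-1,3-diol)
Product: 2 3-(methoxymethoxy)-5-methylphenol
Conditions: MOMCl (1.0 equiv), iPr2NEt, DMF, 0 °C to rt
Reagents that add atoms: chloromethyl methyl ether (MOMCl), COCCl
Why: Williamson-type O-alkylation of a phenol with the reactive α-chloro ether; the two hydroxyls of 1 are equivalent, so limiting MOMCl should give the mono-ether, which is separated from recovered diol and bis-ether (both recyclable).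

Step 2
Reactants: 2 3-(methoxymethoxy)-5-methylphenol
Product: 3 3-(methoxymethoxy)-5-methylphenyl N-isopropylcarbamate
Conditions: iPrNCO, Et3N (cat.), CH2Cl2, rt
Reagents that add atoms: isopropyl isocyanate, CC(C)N=C=O
Why: Amine-catalysed addition of the phenol to the isocyanate (carbamoylation) gives an N-monoalkyl carbamate that directs lithiation strongly and can later be cleaved under mild base.

Step 3
Reactants: 3 3-(methoxymethoxy)-5-methylphenyl N-isopropylcarbamate
Product: 7 3-(methoxymethoxy)-5-methyl-2-(trimethylsilyl)phenyl N-isopropylcarbamate, via N-silyl carbamate 4 (not isolated), via aryllithium 5 (not isolated), via N-silyl C-silyl carbamate 6 (not isolated)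
Conditions: TBSOTf, TMEDA, Et2O, 0 °C to rt; n-BuLi, TMEDA, −78 °C; TMSCl, −78 °C to rt; cold aq. NaHSO4 (brief)
Reagents that add atoms: chlorotrimethylsilane (TMSCl), C[Si](C)(C)Cl
Why: Directed ortho-metalation: after in situ N-silylation of the carbamate N–H, the carbamate and the MOM ether cooperate to place lithium on the carbon between the two oxygens, TMSCl traps it there, and the labile N–Si bond is hydrolysed on work-up.

Step 4
Reactants: 7 3-(methoxymethoxy)-5-methyl-2-(trimethylsilyl)phenyl N-isopropylcarbamate
Product: 9 3-(methoxymethoxy)-5-methyl-2-(trimethylsilyl)phenyl trifluoromethanesulfonate, via silyl phenol 8 (not isolated)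
Conditions: DBU, Et2NH, MeCN, 40 °C; then PhNTf2, rt
Reagents that add atoms: N-phenylbis(trifluoromethanesulfonimide) (PhNTf2), O=S(=O)(N(c1ccccc1)S(=O)(=O)C(F)(F)F)C(F)(F)F
Why: E1cB cleavage of the N-monoalkyl carbamate by DBU (the expelled isocyanate is scavenged by Et2NH) liberates the phenoxide, which is sulfonylated in the same pot by the mild triflating agent PhNTf2 without loss of the aryl silane or the MOM ether.

Step 5
Reactants: 10 2-hydroxy-5-methoxybenzaldehyde
Product: 11 3-bromo-2-hydroxy-5-methoxybenzaldehyde
Conditions: Br2, NaOAc, AcOH, rt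
Reagents that add atoms: bromine, BrBr
Why: Electrophilic aromatic bromination should go to C3, the only free position ortho to the phenol (its para position carries the methoxy group) and a position meta to the deactivating formyl group.

Step 6
Reactants: 11 3-bromo-2-hydroxy-5-methoxybenzaldehyde
Product: 12 2,3-dihydroxy-5-methoxybenzaldehyde
Conditions: aq. NaOH (excess), Cu powder (cat.), reflux, N2; then aq. HCl to pH 2
Reagents that add atoms: sodium hydroxide, [Na+].[OH-]
Why: Copper-mediated hydroxy-debromination (Ullmann-type hydrolysis) of an ortho-bromophenoxide, the reaction type that turns 5-bromovanillin into 5-hydroxyvanillin; the adjacent phenoxide assists copper and, by making the ring electron-rich, keeps the aldehyde from Cannizzaro disproportionation.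

Step 7
Reactants: 12 2,3-dihydroxy-5-methoxybenzaldehyde
Product: 14 2-hydroxy-5-methoxy-3-(methoxymethoxy)benzaldehyde, via disodium catecholate 13 (not isolated)
Conditions: NaH (2.2 equiv), DMF, 0 °C; MOMCl (1.0 equiv), 0 °C to rt; aq. NH4Cl
Reagents that add atoms: chloromethyl methyl ether (MOMCl), COCCl
Why: Regioselective O-alkylation of a catechol dianion: the C2 phenoxide is stabilised by conjugation with and sodium chelation to the formyl group, so the more basic C3 phenoxide should take up the single equivalent of MOMCl.

Step 8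
Reactants: 14 2-hydroxy-5-methoxy-3-(methoxymethoxy)benzaldehyde
Product: 15 2-(hydroxymethyl)-4-methoxy-6-(methoxymethoxy)phenol
Conditions: NaBH4, MeOH, 0 °C; aq. NH4Cl
Reagents that add atoms: none
Why: Borohydride reduction of the aldehyde to the primary benzylic alcohol, with the phenol and the MOM acetal inert to hydride.

Step 9
Reactants: 15 2-(hydroxymethyl)-4-methoxy-6-(methoxymethoxy)phenol
Product: 16 4-methoxy-2-(methoxymethoxy)-6-{[(triisopropylsilyl)oxy]methyl}phenol
Conditions: TIPSCl (1.05 equiv), imidazole, CH2Cl2, 0 °C to rt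
Reagents that add atoms: chlorotriisopropylsilane (TIPSCl), CC(C)[Si](Cl)(C(C)C)C(C)C
Why: Chemoselective silylation: the bulky silyl chloride should react at the unhindered primary benzylic hydroxyl far faster than at the hydrogen-bonded phenol flanked by two ortho substituents, as in the mono-silylation of salicyl alcohols.

Step 10
Reactants: 9 3-(methoxymethoxy)-5-methyl-2-(trimethylsilyl)phenyl trifluoromethanesulfonate; 16 4-methoxy-2-(methoxymethoxy)-6-{[(triisopropylsilyl)oxy]methyl}phenol; 17 carbon dioxide
Product: 21 2-[4-methoxy-2-(methoxymethoxy)-6-{[(triisopropylsilyl)oxy]methyl}phenoxy]-6-(methoxymethoxy)-4-methylbenzoic acid, via potassium phenoxide 18 (not isolated), via aryne 19 (not isolated), via aryl anion adduct 20 (not isolated)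
Conditions: 16 (slight excess), KH, THF, 0 °C; then KF, 18-crown-6, CO2 (1 atm), slow addition of 9, THF, 0 °C to rt; cold 1 M aq. HCl to pH 3
Reagents that add atoms: none
Why: Proposed new method: fluoride attacks the trimethylsilyl group of 9 and expels triflate to give aryne 19, whose triple bond is distorted by the inductively withdrawing MOM-oxy group so that the preformed phenoxide 18 adds at the aryne carbon remote from that oxygen; the aryl anion 20 then lies between the two oxygen-bearing carbons and, with no proton source present, is captured by dissolved CO2 to give the potassium carboxylate. The closest known reaction types are the three-component coupling of arynes with amines and CO2 to give anthranilic acids and the O-arylation of phenols with ortho-silylaryl triflates; the new element is an anionic oxygen nucleophile used together with CO2. No ring is closed and no stereocentre is formed. The step needs regioselectivity (C–O bond at the distal aryne carbon, carboxyl at the proximal one), which the 3-alkoxy substituent secures, and carboxylation in preference to protonation, which is secured by the fully deprotonated phenol, by THF in place of the more acidic acetonitrile and by a CO2-saturated solution. A MOM ether is kept next to the aryne because a prenyl ether there could undergo an intramolecular ene reaction, and the TIPS ether is chosen to withstand KF/18-crown-6.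

Step 11
Reactants: 21 2-[4-methoxy-2-(methoxymethoxy)-6-{[(triisopropylsilyl)oxy]methyl}phenoxy]-6-(methoxymethoxy)-4-methylbenzoic acid
Product: 22 methyl 2-[4-methoxy-2-(methoxymethoxy)-6-{[(triisopropylsilyl)oxy]methyl}phenoxy]-6-(methoxymethoxy)-4-methylbenzoate
Conditions: MeI, K2CO3, DMF, rt
Reagents that add atoms: iodomethane, CI
Why: SN2 O-methylation of the potassium carboxylate takes place at the unhindered methyl iodide and is therefore not slowed by the two ortho substituents that would hamper Fischer esterification.

Step 12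
Reactants: 22 methyl 2-[4-methoxy-2-(methoxymethoxy)-6-{[(triisopropylsilyl)oxy]methyl}phenoxy]-6-(methoxymethoxy)-4-methylbenzoate
Product: 23 methyl 2-hydroxy-6-[2-hydroxy-6-(hydroxymethyl)-4-methoxyphenoxy]-4-methylbenzoate
Conditions: 3 M aq. HCl, MeOH/THF, 40 °C
Reagents that add atoms: none
Why: Acid-catalysed acetal cleavage removes both aryl MOM ethers and acidic solvolysis removes the primary silyl ether in the same pot, while the doubly ortho-substituted methyl benzoate resists hydrolysis and the benzylic alcohol, which has no alkoxy donor para to it and only an aryloxy group ortho, should not ionise.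

Step 13
Reactants: 23 methyl 2-hydroxy-6-[2-hydroxy-6-(hydroxymethyl)-4-methoxyphenoxy]-4-methylbenzoate; 24 prenyl bromide (1-bromo-3-methylbut-2-ene)
Product: 25 methyl 2-{2-(hydroxymethyl)-4-methoxy-6-[(3-methylbut-2-en-1-yl)oxy]phenoxy}-4-methyl-6-[(3-methylbut-2-en-1-yl)oxy]benzoate (CNP0561346.0)
Conditions: 24 (2.5 equiv), K2CO3, DMF, rt to 40 °C
Reagents that add atoms: none
Why: Williamson ether synthesis: carbonate deprotonates only the two phenols, which are O-alkylated by the allylic bromide, whereas the far less acidic primary benzylic alcohol should stay untouched.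

Compound list
1 | orcinol (5-methylbenzene-1,3-diol) | Cc1cc(O)cc(O)c1 | starting material
2 | 3-(methoxymethoxy)-5-methylphenol | COCOc1cc(C)cc(O)c1 | intermediate
3 | 3-(methoxymethoxy)-5-methylphenyl N-isopropylcarbamate | CC(C)NC(=O)Oc1cc(C)cc(OCOC)c1 | intermediate
4 | 3-(methoxymethoxy)-5-methylphenyl N-(tert-butyldimethylsilyl)-N-isopropylcarbamate | CC(C)N(C(=O)Oc1cc(C)cc(OCOC)c1)[Si](C)(C)C(C)(C)C | intermediate (not isolated)
5 | 2-lithio derivative of 4 (lithium on the carbon between the two oxygens) | [Li]c1c(OCOC)cc(C)cc1OC(=O)N(C(C)C)[Si](C)(C)C(C)(C)C | intermediate (not isolated)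
6 | 3-(methoxymethoxy)-5-methyl-2-(trimethylsilyl)phenyl N-(tert-butyldimethylsilyl)-N-isopropylcarbamate | CC(C)N(C(=O)Oc1cc(C)cc(OCOC)c1[Si](C)(C)C)[Si](C)(C)C(C)(C)C | intermediate (not isolated)
7 | 3-(methoxymethoxy)-5-methyl-2-(trimethylsilyl)phenyl N-isopropylcarbamate | CC(C)NC(=O)Oc1cc(C)cc(OCOC)c1[Si](C)(C)C | intermediate
8 | 3-(methoxymethoxy)-5-methyl-2-(trimethylsilyl)phenol | COCOc1cc(C)cc(O)c1[Si](C)(C)C | intermediate (not isolated)
9 | 3-(methoxymethoxy)-5-methyl-2-(trimethylsilyl)phenyl trifluoromethanesulfonate | COCOc1cc(C)cc(OS(=O)(=O)C(F)(F)F)c1[Si](C)(C)C | intermediate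
10 | 2-hydroxy-5-methoxybenzaldehyde | COc1ccc(O)c(C=O)c1 | starting material
11 | 3-bromo-2-hydroxy-5-methoxybenzaldehyde | COc1cc(Br)c(O)c(C=O)c1 | intermediate
12 | 2,3-dihydroxy-5-methoxybenzaldehyde | COc1cc(O)c(O)c(C=O)c1 | intermediate
13 | disodium 3-formyl-5-methoxybenzene-1,2-diolate | COc1cc([O-])c([O-])c(C=O)c1.[Na+].[Na+] | intermediate (not isolated)
14 | 2-hydroxy-5-methoxy-3-(methoxymethoxy)benzaldehyde | COCOc1cc(OC)cc(C=O)c1O | intermediate
15 | 2-(hydroxymethyl)-4-methoxy-6-(methoxymethoxy)phenol | COCOc1cc(OC)cc(CO)c1O | intermediate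
16 | 4-methoxy-2-(methoxymethoxy)-6-{[(triisopropylsilyl)oxy]methyl}phenol | COCOc1cc(OC)cc(CO[Si](C(C)C)(C(C)C)C(C)C)c1O | intermediate
17 | carbon dioxide | O=C=O | starting material
18 | potassium 4-methoxy-2-(methoxymethoxy)-6-{[(triisopropylsilyl)oxy]methyl}phenoxide | COCOc1cc(OC)cc(CO[Si](C(C)C)(C(C)C)C(C)C)c1[O-].[K+] | intermediate (not isolated)
19 | 3-(methoxymethoxy)-5-methylbenzyne | COCOC1=CC(C)=CC#C1 | intermediate (not isolated)
20 | potassium salt of the 2-aryloxy-6-(methoxymethoxy)-4-methylphenyl anion (aryl = ring B of 16) | COCOc1cc(C)cc(Oc2c(CO[Si](C(C)C)(C(C)C)C(C)C)cc(OC)cc2OCOC)[c-]1.[K+] | intermediate (not isolated)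
21 | 2-[4-methoxy-2-(methoxymethoxy)-6-{[(triisopropylsilyl)oxy]methyl}phenoxy]-6-(methoxymethoxy)-4-methylbenzoic acid | OC(=O)c1c(OCOC)cc(C)cc1Oc1c(CO[Si](C(C)C)(C(C)C)C(C)C)cc(OC)cc1OCOC | intermediate
22 | methyl 2-[4-methoxy-2-(methoxymethoxy)-6-{[(triisopropylsilyl)oxy]methyl}phenoxy]-6-(methoxymethoxy)-4-methylbenzoate | COC(=O)c1c(OCOC)cc(C)cc1Oc1c(CO[Si](C(C)C)(C(C)C)C(C)C)cc(OC)cc1OCOC | intermediate
23 | methyl 2-hydroxy-6-[2-hydroxy-6-(hydroxymethyl)-4-methoxyphenoxy]-4-methylbenzoate | COC(=O)c1c(O)cc(C)cc1Oc1c(CO)cc(OC)cc1O | intermediate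
24 | prenyl bromide (1-bromo-3-methylbut-2-ene) | CC(C)=CCBr | starting material
25 | methyl 2-{2-(hydroxymethyl)-4-methoxy-6-[(3-methylbut-2-en-1-yl)oxy]phenoxy}-4-methyl-6-[(3-methylbut-2-en-1-yl)oxy]benzoate | COC(=O)c1c(OCC=C(C)C)cc(C)cc1Oc1c(CO)cc(OC)cc1OCC=C(C)C | target

Total step count: 13. Longest linear sequence: 9 steps (steps 5 to 13).

Steps most likely to fail

Step 10. Three processes could defeat it:
- protonation of the aryl anion before it meets CO2;
- reversible masking of the phenoxide as its carbonate under CO2, with addition through the carbonate oxygen and acyl migration, which would lead to an isomeric aryl ester;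
- O-arylation of the product carboxylate by further aryne.

The fallback builds the ether and the carboxyl carbon separately by known chemistry; it sets out from 16 and returns at 21. Purchased 3-fluoro-5-methylphenol F1 is converted with MOMCl and iPr2NEt in CH2Cl2 into 1-fluoro-3-(methoxymethoxy)-5-methylbenzene F2. Lithiation between fluorine and the MOM-oxy group (n-BuLi, THF, −78 °C) gives [2-fluoro-6-(methoxymethoxy)-4-methylphenyl]lithium F3, which is formylated cold with DMF to 2-fluoro-6-(methoxymethoxy)-4-methylbenzaldehyde F4. Nucleophilic aromatic substitution of the aldehyde-activated fluoride by phenol 16 (K2CO3, DMSO, 100 °C) should give 2-[4-methoxy-2-(methoxymethoxy)-6-{[(triisopropylsilyl)oxy]methyl}phenoxy]-6-(methoxymethoxy)-4-methylbenzaldehyde F5. Pinnick oxidation (NaClO2, NaH2PO4, 2-methyl-2-butene, t-BuOH/H2O) then gives acid 21.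

Step 6. The electron-rich catecholate may degrade oxidatively in hot alkali, or substitution of bromide may stall or give way to hydrodebromination. The fallback avoids the free catechol aldehyde; it sets out from 11 and returns at 16, bypassing steps 6 to 9.
- Benzylation of 11 (BnBr, K2CO3, DMF) gives 2-(benzyloxy)-3-bromo-5-methoxybenzaldehyde F6.
- NaBH4 in MeOH gives [2-(benzyloxy)-3-bromo-5-methoxyphenyl]methanol F7.
- TIPSCl and imidazole give {[2-(benzyloxy)-3-bromo-5-methoxybenzyl]oxy}triisopropylsilane F8.
- Palladium-catalysed hydroxylation of the aryl bromide (Pd2(dba)3, tBuXPhos, KOH, 1,4-dioxane/H2O, 100 °C) gives 2-(benzyloxy)-5-methoxy-3-{[(triisopropylsilyl)oxy]methyl}phenol F9.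
- MOMCl and iPr2NEt give {[2-(benzyloxy)-5-methoxy-3-(methoxymethoxy)benzyl]oxy}triisopropylsilane F10.
- Hydrogenolysis of the benzyl ether (H2, Pd/C, EtOAc) releases phenol 16.

Step 7. Alkylation may occur on the chelated C2 oxygen or on both oxygens. The fallback replaces kinetic differentiation of the dianion by chelation-controlled deprotection; it sets out from 12 and returns at 14. Both phenols are protected with excess MOMCl and iPr2NEt in CH2Cl2 to give 5-methoxy-2,3-bis(methoxymethoxy)benzaldehyde F11. The MOM ether ortho to the formyl group is then cleaved selectively by a chelating Lewis acid (MgBr2·OEt2, CH2Cl2, rt), which binds between the carbonyl oxygen and the neighbouring acetal oxygen, to give 14.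

Further compounds
F1 | step 10 | 3-fluoro-5-methylphenol (purchased) | Cc1cc(O)cc(F)c1
F2 | step 10 | 1-fluoro-3-(methoxymethoxy)-5-methylbenzene | COCOc1cc(C)cc(F)c1
F3 | step 10 | [2-fluoro-6-(methoxymethoxy)-4-methylphenyl]lithium | [Li]c1c(F)cc(C)cc1OCOC
F4 | step 10 | 2-fluoro-6-(methoxymethoxy)-4-methylbenzaldehyde | COCOc1cc(C)cc(F)c1C=O
F5 | step 10 | 2-[4-methoxy-2-(methoxymethoxy)-6-{[(triisopropylsilyl)oxy]methyl}phenoxy]-6-(methoxymethoxy)-4-methylbenzaldehyde | O=Cc1c(OCOC)cc(C)cc1Oc1c(CO[Si](C(C)C)(C(C)C)C(C)C)cc(OC)cc1OCOC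
F6 | step 6 | 2-(benzyloxy)-3-bromo-5-methoxybenzaldehyde | COc1cc(Br)c(OCc2ccccc2)c(C=O)c1
F7 | step 6 | [2-(benzyloxy)-3-bromo-5-methoxyphenyl]methanol | COc1cc(Br)c(OCc2ccccc2)c(CO)c1
F8 | step 6 | {[2-(benzyloxy)-3-bromo-5-methoxybenzyl]oxy}triisopropylsilane | COc1cc(Br)c(OCc2ccccc2)c(CO[Si](C(C)C)(C(C)C)C(C)C)c1
F9 | step 6 | 2-(benzyloxy)-5-methoxy-3-{[(triisopropylsilyl)oxy]methyl}phenol | COc1cc(O)c(OCc2ccccc2)c(CO[Si](C(C)C)(C(C)C)C(C)C)c1
F10 | step 6 | {[2-(benzyloxy)-5-methoxy-3-(methoxymethoxy)benzyl]oxy}triisopropylsilane | COCOc1cc(OC)cc(CO[Si](C(C)C)(C(C)C)C(C)C)c1OCc1ccccc1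
F11 | step 7 | 5-methoxy-2,3-bis(methoxymethoxy)benzaldehyde | COCOc1cc(OC)cc(C=O)c1OCOC
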